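**Retrosynthetic overview**
1. The target is epiafzelechin-(4β→8)-epicatechin-(4β→8)-epicatechin (upper unit rings A/B/C, middle unit rings D/E/F). The last operations are only ester methanolysis and hydrogenolysis of eleven benzyl ethers.
2. Key disconnection: ring C of the upper unit is cut at C2–C3 and at C4–C4a. This is a catalytic asymmetric oxa-Povarov (formal [4+2]) union of an achiral O-aryl oxocarbenium ion (rings A and B, O1, C2) with an (E)-2-acetoxyvinyl group (C3, C4) on C8 of ring D of a protected procyanidin B2. One operation joins the fragments, closes ring C and sets C2, C3 and C4.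
3. Enabling feature: O1 ties C2 (benzylic to the para-oxygenated ring B) to C8a of the phloroglucinol ring A, so C2=O1(+)–C8a=C4a is a stabilised cationic 2-oxadiene with a nucleophilic terminus C4a. C4 is benzylic to C8 of ring D, whose oxygens at C7, C8a (ortho) and C5 (para) stabilise the cation left after C2–C3 bond formation and fix the regiochemistry.
4. The two-carbon partner comes from an 8-bromo dimer (Suzuki–Miyaura vinylation, hydrolysis, acetylation). The dimer comes from a 4β→8 Friedel–Crafts coupling of two units made from (−)-epicatechin, with the C8 bromide serving first as a block and then as the handle.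
5. Ring order: rings D–F and all rings of the lower unit are bought with (−)-epicatechin (four stereocentres bought, C4 of the middle unit relayed from its C3). Rings A and B are bought arenes. Ring C is the only ring formed, in the key step.

Key step: step 9

Assumption: the sense of induction of the chiral acid in the key step cannot be read from precedent, so whichever catalyst antipode delivers the required sense in a trial on a simple 2,4,6-trialkoxy-β-acetoxystyrene is taken; because the alkene partner is a single enantiomer, every stereoisomeric outcome is a separable diastereomer.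

**Step 1**
Reactants: 1 (−)-epicatechin
Product: 2 5,7,3',4'-tetra-O-benzyl-(−)-epicatechin (3-OH free)
Conditions: BnBr (4.4 equiv), K2CO3, DMF, 0 °C to rt
Reagents that add atoms: benzyl bromide, BrCc1ccccc1
Why: Williamson etherification under carbonate conditions alkylates only the four acidic phenols, leaves the secondary 3-OH free and does not touch C2 or C3.

**Step 2**
Reactants: 2 5,7,3',4'-tetra-O-benzyl-(−)-epicatechin
Product: 3 5,7,3',4'-tetra-O-benzyl-4β-(2-ethoxyethoxy)-(−)-epicatechin (2,3-cis, 3,4-trans)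
Conditions: DDQ, 2-ethoxyethanol, CH2Cl2, rt
Reagents that add atoms: 2-ethoxyethanol, CCOCCO
Why: DDQ benzylic oxidation abstracts hydride from C4 to give the cation stabilised by the dialkoxy ring, and the alcohol traps it anti to the axial 3-OH, which sets the 4β ether.

**Step 3**
Reactants: 3 5,7,3',4'-tetra-O-benzyl-4β-(2-ethoxyethoxy)-(−)-epicatechin
Product: 4 8-bromo-5,7,3',4'-tetra-O-benzyl-4β-(2-ethoxyethoxy)-(−)-epicatechin
Conditions: NBS (1.0 equiv), CH2Cl2, −78 to 0 °C
Reagents that add atoms: N-bromosuccinimide, O=C1CCC(=O)N1Br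
Why: Electrophilic aromatic bromination of benzylated flavan-3-ols goes to C8, the most nucleophilic ring position, and no stereocentre is touched.

**Step 4**
Reactants: 4 8-bromo-5,7,3',4'-tetra-O-benzyl-4β-(2-ethoxyethoxy)-(−)-epicatechin; 2 5,7,3',4'-tetra-O-benzyl-(−)-epicatechin (2 equiv, excess recovered)
Product: 5 8-bromo-octa-O-benzylprocyanidin B2 [8-bromo-tetra-O-benzylepicatechin-(4β→8)-tetra-O-benzylepicatechin; both 3-OH free]
Conditions: TMSOTf (0.2 equiv), 4 Å MS, CH2Cl2, −78 to −40 °C; Et3N quench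
Reagents that add atoms: none
Why: In this standard interflavan Friedel–Crafts alkylation the C4 ether ionises and C8 of 2 attacks the cation anti to the axial 3-OH (4β, 3,4-trans), while the C8 bromide stops 4 from acting as its own nucleophile.

**Step 5**
Reactants: 5 8-bromo-octa-O-benzylprocyanidin B2; 6 (E)-2-(2-ethoxyvinyl)-4,4,5,5-tetramethyl-1,3,2-dioxaborolane
Product: 7 8-[(E)-2-ethoxyvinyl]-octa-O-benzylprocyanidin B2
Conditions: Pd(OAc)2 (5 mol %), SPhos (10 mol %), K3PO4, dioxane/H2O, 80 °C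
Reagents that add atoms: none
Why: Suzuki–Miyaura coupling with a bulky electron-rich biarylphosphine handles the di-ortho-alkoxy aryl bromide, keeps the alkene geometry and tolerates the free alcohols.

**Step 6**
Reactants: 7 8-[(E)-2-ethoxyvinyl]-octa-O-benzylprocyanidin B2
Product: 8 8-(2-oxoethyl)-octa-O-benzylprocyanidin B2 (arylacetaldehyde)
Conditions: 1 M aq HCl, THF, 0 °C to rt
Reagents that add atoms: water, O
Why: Acid-catalysed enol ether hydrolysis ends irreversibly in the aldehyde under conditions too mild to cleave the benzylated interflavan bond.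

**Step 7**
Reactants: 8 8-(2-oxoethyl)-octa-O-benzylprocyanidin B2
Product: 9 8-[(E)-2-acetoxyvinyl]-3,3''-di-O-acetyl-octa-O-benzylprocyanidin B2
Conditions: Ac2O (excess), Et3N, DMAP (cat.), CH2Cl2, rt
Reagents that add atoms: acetic anhydride, CC(=O)OC(C)=O
Why: DMAP-catalysed acylation esterifies both secondary alcohols and O-acetylates the readily formed arylacetaldehyde enolate, and the (E)-enol acetate should prevail because the oxygen of the (Z)-enolate lies under the di-ortho-substituted ring D and is acylated more slowly.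

**Step 8**
Reactants: 10 4-(benzyloxy)benzaldehyde; 11 3,5-bis(benzyloxy)phenol
Product: 13 [4-(benzyloxy)phenyl][3,5-bis(benzyloxy)phenoxy]methyl pivalate (racemic), via alpha-chlorobenzyl pivalate 12 (not isolated)
Conditions: 10, PivCl, ZnCl2 (2 mol %), CH2Cl2, 0 °C; then added to 11, Cs2CO3, MeCN, 0 °C; filtration through Et3N-deactivated silica
Reagents that add atoms: pivaloyl chloride, CC(C)(C)C(=O)Cl
Why: ZnCl2-catalysed addition of an acyl chloride to an aldehyde gives the α-chloroalkyl ester, which O-alkylates the caesium phenoxide as in acyloxyalkyl ether formation; the bulky pivaloyl group suppresses acyl transfer, and the racemic centre is irrelevant because it becomes planar in step 9.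

**Step 9**
Reactants: 9 8-[(E)-2-acetoxyvinyl]-3,3''-di-O-acetyl-octa-O-benzylprocyanidin B2; 13 [4-(benzyloxy)phenyl][3,5-bis(benzyloxy)phenoxy]methyl pivalate
Product: 16 tri-O-acetyl-undeca-O-benzyl-epiafzelechin-(4β→8)-epicatechin-(4β→8)-epicatechin, via oxocarbenium ion 14 (not isolated), via C4 benzylic cation 15 (not isolated)
Conditions: 3,3'-bis(2,4,6-triisopropylphenyl)-1,1'-binaphthyl-2,2'-diyl N-triflylphosphoramide (10 mol %, the enantiomer that gives 2R in ring C), 13 (1.3 equiv, syringe pump), 4 Å MS, toluene/CH2Cl2, −70 °C; Et3N quench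
Reagents that add atoms: none
Why: Proposed new method: the chiral acid protonates the pivalate of 13 and expels pivalic acid to give the (E)-O-aryl oxocarbenium ion 14 (cationic 2-oxadiene C2=O1(+)–C8a=C4a) as a contact ion pair, the acetoxy-bearing alkene carbon of 9 attacks C2 (C2–C3 bond) to give cation 15, and the ortho carbon of the phenoxy ring attacks C4 (C4–C4a bond) and loses the proton that regenerates the acid, a polar stepwise formal [4+2] cycloaddition. The closest known reaction types are the SnCl4-promoted oxa-Povarov reaction of aryl oxocarbenium ions with styrenes, the chiral phosphoric acid catalysed Povarov reaction and chiral-anion-controlled Prins additions to styrenes; new are the β-acetoxystyrene as the two-carbon partner and counteranion control of an O-aryl oxocarbenium ion. Ring C is the only ring closed, by a 6-exo-trig Friedel–Crafts attack on the quinone-methide-like C4=C8(ring D) cation (6-exo-tet if its bridged acetoxonium form reacts). C2 (R) is set by the chiral anion, which binds the acidic C2–H of 14 and covers its Re face so that the alkene arrives at the Si face; C3 (R) follows from the compact synclinal transition state, in which the very large ring D substituent of the (E)-alkene must point away from ring A (exo) and the small acetoxy group lies endo over O1, so that the Si face of C3 meets the Si face of C2 (2,3-cis); C4 is set in the closure, because allylic strain holds C3–H in the plane of ring D in 15, the acetoxy group covers or bridges one face of C4, and the ring A carbon tethered through C2 can reach only the opposite face (3,4-trans, 4β). The step needs attack through C3 and not C4 of the alkene, secured by the three oxygen donors of ring D, by the acetyl group that damps the enol oxygen and by the steric shielding of C4; it needs the alkene to outrun the free C6–H positions of 9 and the electron-rich ring of un-ionised 13, secured by the higher nucleophilicity of the trialkoxystyrene and by slow addition of 13; and it needs a single Friedel–Crafts regiochemistry, guaranteed by the symmetry of the 3,5-dibenzyloxyphenoxy ring.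

**Step 10**
Reactants: 16 tri-O-acetyl-undeca-O-benzyl-epiafzelechin-(4β→8)-epicatechin-(4β→8)-epicatechin
Product: 17 undeca-O-benzyl-epiafzelechin-(4β→8)-epicatechin-(4β→8)-epicatechin (three free 3-OH)
Conditions: K2CO3 (0.3 equiv), MeOH/THF, rt
Reagents that add atoms: none
Why: Base-catalysed transesterification removes the three acetates, while benzyl ethers, interflavan bonds and all stereocentres are inert to mild base.

**Step 11**
Reactants: 17 undeca-O-benzyl-epiafzelechin-(4β→8)-epicatechin-(4β→8)-epicatechin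
Product: 18 epiafzelechin-(4β→8)-epicatechin-(4β→8)-epicatechin (target)
Conditions: H2 (1 atm), Pd(OH)2/C, THF/MeOH/H2O, rt
Reagents that add atoms: none
Why: Neutral catalytic hydrogenolysis cleaves all eleven benzyl ethers without acid or base, so the acid-labile interflavan bonds and the base-labile C2 centres are kept.

**Compound list**
1 | (−)-epicatechin, (2R,3R) | c1c(O)cc(O)c2c1O[C@H](c3ccc(O)c(O)c3)[C@H](O)C2 | starting material
2 | 5,7,3',4'-tetra-O-benzyl-(−)-epicatechin | c1c(OCc5ccccc5)cc(OCc5ccccc5)c2c1O[C@H](c3ccc(OCc5ccccc5)c(OCc5ccccc5)c3)[C@H](O)C2 | intermediate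
3 | 5,7,3',4'-tetra-O-benzyl-4β-(2-ethoxyethoxy)-(−)-epicatechin | c1c(OCc5ccccc5)cc(OCc5ccccc5)c2c1O[C@H](c3ccc(OCc5ccccc5)c(OCc5ccccc5)c3)[C@H](O)[C@H]2OCCOCC | intermediate
4 | 8-bromo-5,7,3',4'-tetra-O-benzyl-4β-(2-ethoxyethoxy)-(−)-epicatechin | Brc1c(OCc5ccccc5)cc(OCc5ccccc5)c2c1O[C@H](c3ccc(OCc5ccccc5)c(OCc5ccccc5)c3)[C@H](O)[C@H]2OCCOCC | intermediate
5 | 8-bromo-octa-O-benzylprocyanidin B2 (bromine on C8 of the upper unit of the dimer, 4β→8 link) | Brc1c(OCc5ccccc5)cc(OCc5ccccc5)c2c1O[C@H](c3ccc(OCc5ccccc5)c(OCc5ccccc5)c3)[C@H](O)[C@H]2c1c(OCc5ccccc5)cc(OCc5ccccc5)c2c1O[C@H](c3ccc(OCc5ccccc5)c(OCc5ccccc5)c3)[C@H](O)C2 | intermediate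
6 | (E)-2-(2-ethoxyvinyl)-4,4,5,5-tetramethyl-1,3,2-dioxaborolane | CCO/C=C/B1OC(C)(C)C(C)(C)O1 | starting material
7 | 8-[(E)-2-ethoxyvinyl]-octa-O-benzylprocyanidin B2 | CCO/C=C/c1c(OCc5ccccc5)cc(OCc5ccccc5)c2c1O[C@H](c3ccc(OCc5ccccc5)c(OCc5ccccc5)c3)[C@H](O)[C@H]2c1c(OCc5ccccc5)cc(OCc5ccccc5)c2c1O[C@H](c3ccc(OCc5ccccc5)c(OCc5ccccc5)c3)[C@H](O)C2 | intermediate
8 | 8-(2-oxoethyl)-octa-O-benzylprocyanidin B2 | O=CCc1c(OCc5ccccc5)cc(OCc5ccccc5)c2c1O[C@H](c3ccc(OCc5ccccc5)c(OCc5ccccc5)c3)[C@H](O)[C@H]2c1c(OCc5ccccc5)cc(OCc5ccccc5)c2c1O[C@H](c3ccc(OCc5ccccc5)c(OCc5ccccc5)c3)[C@H](O)C2 | intermediate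
9 | 8-[(E)-2-acetoxyvinyl]-3,3''-di-O-acetyl-octa-O-benzylprocyanidin B2 | CC(=O)O/C=C/c1c(OCc5ccccc5)cc(OCc5ccccc5)c2c1O[C@H](c3ccc(OCc5ccccc5)c(OCc5ccccc5)c3)[C@H](OC(C)=O)[C@H]2c1c(OCc5ccccc5)cc(OCc5ccccc5)c2c1O[C@H](c3ccc(OCc5ccccc5)c(OCc5ccccc5)c3)[C@H](OC(C)=O)C2 | intermediate
10 | 4-(benzyloxy)benzaldehyde | O=Cc1ccc(OCc2ccccc2)cc1 | starting material
11 | 3,5-bis(benzyloxy)phenol | Oc1cc(OCc2ccccc2)cc(OCc2ccccc2)c1 | starting material
12 | chloro[4-(benzyloxy)phenyl]methyl pivalate (racemic) | CC(C)(C)C(=O)OC(Cl)c1ccc(OCc2ccccc2)cc1 | intermediate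
13 | [4-(benzyloxy)phenyl][3,5-bis(benzyloxy)phenoxy]methyl pivalate (racemic) | CC(C)(C)C(=O)OC(Oc1cc(OCc2ccccc2)cc(OCc2ccccc2)c1)c1ccc(OCc2ccccc2)cc1 | intermediate
14 | (E)-[4-(benzyloxy)benzylidene][3,5-bis(benzyloxy)phenyl]oxonium ion (paired with the chiral anion) | O(Cc5ccccc5)c1ccc(/C=[O+]/c3cc(OCc5ccccc5)cc(OCc5ccccc5)c3)cc1 | intermediate
15 | open C2–C3 adduct, (2R,3R), cation at C4 stabilised by ring D (in equilibrium with its acetoxonium form) | O(Cc5ccccc5)c1ccc([C@@H](Oc3cc(OCc5ccccc5)cc(OCc5ccccc5)c3)[C@H](OC(C)=O)[CH+]c3c(OCc5ccccc5)cc(OCc5ccccc5)c4c3O[C@H](c3ccc(OCc5ccccc5)c(OCc5ccccc5)c3)[C@H](OC(C)=O)[C@H]4c3c(OCc5ccccc5)cc(OCc5ccccc5)c4c3O[C@H](c3ccc(OCc5ccccc5)c(OCc5ccccc5)c3)[C@H](OC(C)=O)C4)cc1 | intermediate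
16 | tri-O-acetyl-undeca-O-benzyl-epiafzelechin-(4β→8)-epicatechin-(4β→8)-epicatechin | O(Cc5ccccc5)c1ccc([C@H]2Oc3cc(OCc5ccccc5)cc(OCc5ccccc5)c3[C@H](c3c(OCc5ccccc5)cc(OCc5ccccc5)c4c3O[C@H](c3ccc(OCc5ccccc5)c(OCc5ccccc5)c3)[C@H](OC(C)=O)[C@H]4c3c(OCc5ccccc5)cc(OCc5ccccc5)c4c3O[C@H](c3ccc(OCc5ccccc5)c(OCc5ccccc5)c3)[C@H](OC(C)=O)C4)[C@H]2OC(C)=O)cc1 | intermediate
17 | undeca-O-benzyl-epiafzelechin-(4β→8)-epicatechin-(4β→8)-epicatechin | O(Cc5ccccc5)c1ccc([C@H]2Oc3cc(OCc5ccccc5)cc(OCc5ccccc5)c3[C@H](c3c(OCc5ccccc5)cc(OCc5ccccc5)c4c3O[C@H](c3ccc(OCc5ccccc5)c(OCc5ccccc5)c3)[C@H](O)[C@H]4c3c(OCc5ccccc5)cc(OCc5ccccc5)c4c3O[C@H](c3ccc(OCc5ccccc5)c(OCc5ccccc5)c3)[C@H](O)C4)[C@H]2O)cc1 | intermediate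
18 | epiafzelechin-(4β→8)-epicatechin-(4β→8)-epicatechin | Oc1ccc([C@H]2Oc3cc(O)cc(O)c3[C@H](c3c(O)cc(O)c4c3O[C@H](c3ccc(O)c(O)c3)[C@H](O)[C@H]4c3c(O)cc(O)c4c3O[C@H](c3ccc(O)c(O)c3)[C@H](O)C4)[C@H]2O)cc1 | target

**Total step count:** 11. **Longest linear sequence:** 10 steps (steps 1–7 and 9–11).

**Steps most likely to fail**

1. **Step 9.**
   - What may go wrong: the counteranion may give weak facial control with so large a nucleophile. The first C–C bond formation may also become reversible, so that the faster-closing 2,3-trans adduct drains the mixture. The electron-rich ring of un-ionised acetal may be alkylated.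
   - Fallback (known interflavan Friedel–Crafts chemistry, from 5 back to 17): 5 is debrominated by bromine–lithium exchange (n-BuLi, THF, −78 °C, then MeOH) to octa-O-benzylprocyanidin B2 F1. Bought (−)-epiafzelechin F2 is benzylated (BnBr, K2CO3, DMF) to 5,7,4'-tri-O-benzylepiafzelechin F3. F3 is oxidised with DDQ and 2-ethoxyethanol to 5,7,4'-tri-O-benzyl-4β-(2-ethoxyethoxy)epiafzelechin F4. TMSOTf-mediated coupling of F4 with an excess of F1 at −78 °C, with attack by C8 of ring D anti to the axial 3-OH, should give 17 directly.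

2. **Step 8.**
   - What may go wrong: the very labile α-chloro ester may ionise and hydrolyse prematurely. Acyl transfer to the phenoxide or C-alkylation of the ambident phenoxide may compete, and the product may decompose on purification.
   - Fallback (from 10 and 11, back to 16 through the same ion 14): 10 is converted with SOCl2 and catalytic DMF into 1-(benzyloxy)-4-(dichloromethyl)benzene F5. F5 is treated at once with two equivalents of 11 and Cs2CO3 in MeCN to give 4-(benzyloxy)benzaldehyde bis[3,5-bis(benzyloxy)phenyl] acetal F6. Both leaving groups of this symmetric acetal are the same, so under the conditions of step 9 it can ionise only to 14, and it takes the place of 13.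

3. **Step 7.**
   - What may go wrong: enolate geometry may be poorly controlled during O-acetylation, and the arylacetaldehyde may self-condense by an aldol reaction.
   - Fallback (from 5 back to 9, geometry carried by a stereodefined alkenylboronate): 5 is acetylated (Ac2O, DMAP, pyridine) to 8-bromo-3,3''-di-O-acetyl-octa-O-benzylprocyanidin B2 F7. F7 is mono-coupled with an excess of (E)-1,2-bis(4,4,5,5-tetramethyl-1,3,2-dioxaborolan-2-yl)ethene (Pd(OAc)2, SPhos, CsF, dioxane) to the (E)-styrylboronate F8. Stereoretentive Chan–Lam-type acetoxylation of F8 (Cu(OAc)2, Et3N, 4 Å MS, air, CH2Cl2) should give 9.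

**Further compounds**
F1 | step 9 | octa-O-benzylprocyanidin B2 | c1c(OCc5ccccc5)cc(OCc5ccccc5)c2c1O[C@H](c3ccc(OCc5ccccc5)c(OCc5ccccc5)c3)[C@H](O)[C@H]2c1c(OCc5ccccc5)cc(OCc5ccccc5)c2c1O[C@H](c3ccc(OCc5ccccc5)c(OCc5ccccc5)c3)[C@H](O)C2
F2 | step 9 | (−)-epiafzelechin (bought) | c1c(O)cc(O)c2c1O[C@H](c3ccc(O)cc3)[C@H](O)C2
F3 | step 9 | 5,7,4'-tri-O-benzylepiafzelechin | c1c(OCc5ccccc5)cc(OCc5ccccc5)c2c1O[C@H](c3ccc(OCc5ccccc5)cc3)[C@H](O)C2
F4 | step 9 | 5,7,4'-tri-O-benzyl-4β-(2-ethoxyethoxy)epiafzelechin | c1c(OCc5ccccc5)cc(OCc5ccccc5)c2c1O[C@H](c3ccc(OCc5ccccc5)cc3)[C@H](O)[C@H]2OCCOCC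
F5 | step 8 | 1-(benzyloxy)-4-(dichloromethyl)benzene | ClC(Cl)c1ccc(OCc2ccccc2)cc1
F6 | step 8 | 4-(benzyloxy)benzaldehyde bis[3,5-bis(benzyloxy)phenyl] acetal | C(Oc1cc(OCc2ccccc2)cc(OCc2ccccc2)c1)(Oc1cc(OCc2ccccc2)cc(OCc2ccccc2)c1)c1ccc(OCc2ccccc2)cc1
F7 | step 7 | 8-bromo-3,3''-di-O-acetyl-octa-O-benzylprocyanidin B2 | Brc1c(OCc5ccccc5)cc(OCc5ccccc5)c2c1O[C@H](c3ccc(OCc5ccccc5)c(OCc5ccccc5)c3)[C@H](OC(C)=O)[C@H]2c1c(OCc5ccccc5)cc(OCc5ccccc5)c2c1O[C@H](c3ccc(OCc5ccccc5)c(OCc5ccccc5)c3)[C@H](OC(C)=O)C2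
F8 | step 7 | 8-[(E)-2-(4,4,5,5-tetramethyl-1,3,2-dioxaborolan-2-yl)vinyl]-3,3''-di-O-acetyl-octa-O-benzylprocyanidin B2 | CC1(C)OB(/C=C/c2c(OCc5ccccc5)cc(OCc5ccccc5)c3c2O[C@H](c4ccc(OCc5ccccc5)c(OCc5ccccc5)c4)[C@H](OC(C)=O)[C@H]3c2c(OCc5ccccc5)cc(OCc5ccccc5)c3c2O[C@H](c4ccc(OCc5ccccc5)c(OCc5ccccc5)c4)[C@H](OC(C)=O)C3)OC1(C)C
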